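**Retrosynthetic overview**

- Numbering: ring A is C1–C6 with its chain C7–C8–C9; ring B is C1'–C6' with its chain C7'–C8'–C9'. The strategy rests on the ether bond O8–C4'. The oxygen on C8 is bonded to C4' of ring B, which lies between the methoxy-bearing C3' and C5' and para to C1', the carbon that carries the propenol chain. With C1' at the formyl level, a fluorine on C4' is open to ipso substitution.
- Disconnections, from the target backwards: C7'=C8' by Horner–Wadsworth–Emmons olefination, then ester reduction to C9'–OH; O8–C4' by SNAr of the C8 alkoxide on 4-fluoro-3,5-dimethoxybenzaldehyde; C1–C7 by addition of a ring A Grignard reagent to (R)-glyceraldehyde acetonide, which brings C8 as R and directs C7 to S (erythro).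
- Rings: both benzene rings are bought and no ring is formed. The dioxolane of the glyceraldehyde unit is opened before the key step, so that C8–OH is the only free hydroxyl (C7–O as an acetal ether, C9–O and the phenol as silyl ethers).

Key step: step 6

Remark: the minor C7 epimer expected from step 2 is assumed to be separable by chromatography, so all later compounds are drawn as single diastereomers.

**Route**

Step 1
Reactants: 1 4-bromo-2,6-dimethoxyphenol
Product: 2 (4-bromo-2,6-dimethoxyphenoxy)triisopropylsilane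
Conditions: TIPSCl, imidazole, DMF, rt
Reagents that add atoms: chlorotriisopropylsilane, CC(C)[Si](Cl)(C(C)C)C(C)C
Why: Imidazole-promoted O-silylation of the phenol gives a triisopropylsilyl ether, shielded further by the two ortho methoxy groups, that should survive the Grignard, amide-base, phosphonate and hydride steps and fall to fluoride at the end.

Step 2
Reactants: 2 (4-bromo-2,6-dimethoxyphenoxy)triisopropylsilane; 3 (R)-2,2-dimethyl-1,3-dioxolane-4-carbaldehyde
Product: 5 (S)-[(4R)-2,2-dimethyl-1,3-dioxolan-4-yl]{3,5-dimethoxy-4-[(triisopropylsilyl)oxy]phenyl}methanol (anti adduct), via ring A Grignard reagent 4 (not isolated)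
Conditions: Mg, THF, reflux; then 3, THF, −78 → −20 °C; then aq NH4Cl
Reagents that add atoms: none
Why: Grignard formation and 1,2-addition to the α-alkoxy aldehyde under Felkin–Anh (non-chelation) control in THF, in which the aryl group should attack the formyl carbon anti to the C8–O bond of the dioxolane and so set C7 as S (anti, erythro) beside the R centre C8 taken unchanged from 3, the minor syn epimer being removed by chromatography.

Step 3
Reactants: 5 (S)-[(4R)-2,2-dimethyl-1,3-dioxolan-4-yl]{3,5-dimethoxy-4-[(triisopropylsilyl)oxy]phenyl}methanol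
Product: 6 {4-[(S)-[(4R)-2,2-dimethyl-1,3-dioxolan-4-yl]{[2-(trimethylsilyl)ethoxy]methoxy}methyl]-2,6-dimethoxyphenoxy}triisopropylsilane (C7 SEM ether of 5)
Conditions: SEMCl, i-Pr2NEt, Bu4NI (cat.), CH2Cl2, 40 °C
Reagents that add atoms: 2-(trimethylsilyl)ethoxymethyl chloride, C[Si](C)(C)CCOCCl
Why: Iodide-catalysed O-alkylation of the secondary alcohol with the chloromethyl ether gives an acetal-type ether that cannot migrate to a neighbouring alkoxide and is stable to the mild acid of step 4.

Step 4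
Reactants: 6 C7 SEM ether of 5
Product: 7 (2R,3S)-3-{3,5-dimethoxy-4-[(triisopropylsilyl)oxy]phenyl}-3-{[2-(trimethylsilyl)ethoxy]methoxy}propane-1,2-diol
Conditions: AcOH–H2O–THF (3:1:1), 40 °C
Reagents that add atoms: none
Why: Acid-catalysed hydrolysis of the terminal isopropylidene acetal, the most acid-labile group present, in aqueous acetic acid, which should leave the SEM ether and the aryl silyl ether in place.

Step 5
Reactants: 7 (2R,3S)-3-{3,5-dimethoxy-4-[(triisopropylsilyl)oxy]phenyl}-3-{[2-(trimethylsilyl)ethoxy]methoxy}propane-1,2-diol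
Product: 8 (1S,2R)-1-{3,5-dimethoxy-4-[(triisopropylsilyl)oxy]phenyl}-3-[(triisopropylsilyl)oxy]-1-{[2-(trimethylsilyl)ethoxy]methoxy}propan-2-ol
Conditions: TIPSCl, imidazole, CH2Cl2, 0 °C → rt
Reagents that add atoms: chlorotriisopropylsilane, CC(C)[Si](Cl)(C(C)C)C(C)C
Why: Sterically controlled silylation, in which the bulky chlorosilane should react at the primary C9–OH and leave the hindered secondary C8–OH free.

Step 6
Reactants: 8 (1S,2R)-1-{3,5-dimethoxy-4-[(triisopropylsilyl)oxy]phenyl}-3-[(triisopropylsilyl)oxy]-1-{[2-(trimethylsilyl)ethoxy]methoxy}propan-2-ol; 9 4-fluoro-3,5-dimethoxybenzaldehyde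
Product: 11 4-{[(1S,2R)-1-{3,5-dimethoxy-4-[(triisopropylsilyl)oxy]phenyl}-3-[(triisopropylsilyl)oxy]-1-{[2-(trimethylsilyl)ethoxy]methoxy}propan-2-yl]oxy}-3,5-dimethoxybenzaldehyde, via potassium C8 alkoxide 10 (not isolated)
Conditions: KN(SiMe3)2 (0.98 equiv), THF, −78 → 0 °C; then 9, THF–DMF, 0 → 40 °C; then aq NH4Cl
Reagents that add atoms: none
Why: Addition–elimination (SNAr): the potassium alkoxide 10 adds to C4' of 9 ipso to fluorine, the charge of the Meisenheimer adduct sits on C3', C5' and C1' and runs out onto the formyl oxygen, and loss of fluoride as KF restores ring B. The closest known reaction type is the etherification of 4-fluorobenzaldehydes with alkali alkoxides of secondary alcohols; here the methoxy groups on C3' and C5' should slow the addition but not block the perpendicular approach to C4', and fluorine is the best leaving group when addition is rate-limiting. No ring is closed and no stereocentre is made: the O–C8 bond is never broken, so C8 stays R and C7 stays S (erythro). The step needs site selectivity for O8, which is secured because C8–OH is the only free hydroxyl, the C7 acetal cannot shift, and the primary triisopropylsilyl ether is the common silyl group least prone to a 1,4 oxygen-to-oxygen shift at the low temperature at which the alkoxide is made and used. It also needs chemoselectivity against the carbonyl group: 9 has no α-hydrogen, addition of 10 to C=O is reversible, and slightly less than one equivalent of KN(SiMe3)2 leaves no amide to turn the aldehyde into an N-silyl imine.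

Step 7
Reactants: 11 protected 8-O-4' ether aldehyde; 12 triethyl phosphonoacetate
Product: 13 ethyl (E)-3-(4-{[(1S,2R)-1-{3,5-dimethoxy-4-[(triisopropylsilyl)oxy]phenyl}-3-[(triisopropylsilyl)oxy]-1-{[2-(trimethylsilyl)ethoxy]methoxy}propan-2-yl]oxy}-3,5-dimethoxyphenyl)prop-2-enoate
Conditions: LiCl, DBU, MeCN–THF, rt
Reagents that add atoms: none
Why: Horner–Wadsworth–Emmons olefination in its mild lithium chloride/amidine-base form, in which the stabilised phosphonate should give the E enoate while the weak base leaves both silyl ethers and the acetal alone.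

Step 8
Reactants: 13 protected ethyl (E)-cinnamate
Product: 14 (E)-3-(4-{[(1S,2R)-1-{3,5-dimethoxy-4-[(triisopropylsilyl)oxy]phenyl}-3-[(triisopropylsilyl)oxy]-1-{[2-(trimethylsilyl)ethoxy]methoxy}propan-2-yl]oxy}-3,5-dimethoxyphenyl)prop-2-en-1-ol
Conditions: i-Bu2AlH, CH2Cl2, −78 °C; then aq potassium sodium tartrate
Reagents that add atoms: none
Why: 1,2-Reduction of the conjugated ester by the aluminium hydride at low temperature should give the E allylic alcohol without touching the alkene, the silyl ethers or the acetal.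

Step 9
Reactants: 14 protected allylic alcohol
Product: 15 (1S,2R)-1-(4-hydroxy-3,5-dimethoxyphenyl)-2-{4-[(E)-3-hydroxyprop-1-en-1-yl]-2,6-dimethoxyphenoxy}propane-1,3-diol (target)
Conditions: Bu4NF, THF–DMPU, rt → 50 °C; then AcOH
Reagents that add atoms: none
Why: Fluoride-induced desilylation cleaves both triisopropylsilyl ethers and fragments the SEM group (attack at silicon, loss of ethylene and formaldehyde), and since no C–O bond at C7 or C8 is broken the 7S,8R (erythro) configuration is carried into the target.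

**Compound list**

1 | 4-bromo-2,6-dimethoxyphenol | COc1cc(Br)cc(OC)c1O | starting material
2 | (4-bromo-2,6-dimethoxyphenoxy)triisopropylsilane | COc1cc(Br)cc(OC)c1O[Si](C(C)C)(C(C)C)C(C)C | intermediate
3 | (R)-2,2-dimethyl-1,3-dioxolane-4-carbaldehyde | O=C[C@H]1COC(C)(C)O1 | starting material
4 | {3,5-dimethoxy-4-[(triisopropylsilyl)oxy]phenyl}magnesium bromide | COc1cc([Mg]Br)cc(OC)c1O[Si](C(C)C)(C(C)C)C(C)C | intermediate
5 | (S)-[(4R)-2,2-dimethyl-1,3-dioxolan-4-yl]{3,5-dimethoxy-4-[(triisopropylsilyl)oxy]phenyl}methanol | COc1cc([C@H](O)[C@H]2COC(C)(C)O2)cc(OC)c1O[Si](C(C)C)(C(C)C)C(C)C | intermediate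
6 | {4-[(S)-[(4R)-2,2-dimethyl-1,3-dioxolan-4-yl]{[2-(trimethylsilyl)ethoxy]methoxy}methyl]-2,6-dimethoxyphenoxy}triisopropylsilane | COc1cc([C@H](OCOCC[Si](C)(C)C)[C@H]2COC(C)(C)O2)cc(OC)c1O[Si](C(C)C)(C(C)C)C(C)C | intermediate
7 | (2R,3S)-3-{3,5-dimethoxy-4-[(triisopropylsilyl)oxy]phenyl}-3-{[2-(trimethylsilyl)ethoxy]methoxy}propane-1,2-diol | COc1cc([C@H](OCOCC[Si](C)(C)C)[C@H](O)CO)cc(OC)c1O[Si](C(C)C)(C(C)C)C(C)C | intermediate
8 | (1S,2R)-1-{3,5-dimethoxy-4-[(triisopropylsilyl)oxy]phenyl}-3-[(triisopropylsilyl)oxy]-1-{[2-(trimethylsilyl)ethoxy]methoxy}propan-2-ol | COc1cc([C@H](OCOCC[Si](C)(C)C)[C@@H](CO[Si](C(C)C)(C(C)C)C(C)C)O)cc(OC)c1O[Si](C(C)C)(C(C)C)C(C)C | intermediate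
9 | 4-fluoro-3,5-dimethoxybenzaldehyde | COc1cc(C=O)cc(OC)c1F | starting material
10 | potassium (1S,2R)-1-{3,5-dimethoxy-4-[(triisopropylsilyl)oxy]phenyl}-3-[(triisopropylsilyl)oxy]-1-{[2-(trimethylsilyl)ethoxy]methoxy}propan-2-olate | COc1cc([C@H](OCOCC[Si](C)(C)C)[C@@H](CO[Si](C(C)C)(C(C)C)C(C)C)[O-])cc(OC)c1O[Si](C(C)C)(C(C)C)C(C)C.[K+] | intermediate
11 | 4-{[(1S,2R)-1-{3,5-dimethoxy-4-[(triisopropylsilyl)oxy]phenyl}-3-[(triisopropylsilyl)oxy]-1-{[2-(trimethylsilyl)ethoxy]methoxy}propan-2-yl]oxy}-3,5-dimethoxybenzaldehyde | COc1cc([C@H](OCOCC[Si](C)(C)C)[C@@H](CO[Si](C(C)C)(C(C)C)C(C)C)Oc2c(OC)cc(C=O)cc2OC)cc(OC)c1O[Si](C(C)C)(C(C)C)C(C)C | intermediate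
12 | triethyl phosphonoacetate | CCOC(=O)CP(=O)(OCC)OCC | starting material
13 | ethyl (E)-3-(4-{[(1S,2R)-1-{3,5-dimethoxy-4-[(triisopropylsilyl)oxy]phenyl}-3-[(triisopropylsilyl)oxy]-1-{[2-(trimethylsilyl)ethoxy]methoxy}propan-2-yl]oxy}-3,5-dimethoxyphenyl)prop-2-enoate | COc1cc([C@H](OCOCC[Si](C)(C)C)[C@@H](CO[Si](C(C)C)(C(C)C)C(C)C)Oc2c(OC)cc(/C=C/C(=O)OCC)cc2OC)cc(OC)c1O[Si](C(C)C)(C(C)C)C(C)C | intermediate
14 | (E)-3-(4-{[(1S,2R)-1-{3,5-dimethoxy-4-[(triisopropylsilyl)oxy]phenyl}-3-[(triisopropylsilyl)oxy]-1-{[2-(trimethylsilyl)ethoxy]methoxy}propan-2-yl]oxy}-3,5-dimethoxyphenyl)prop-2-en-1-ol | COc1cc([C@H](OCOCC[Si](C)(C)C)[C@@H](CO[Si](C(C)C)(C(C)C)C(C)C)Oc2c(OC)cc(/C=C/CO)cc2OC)cc(OC)c1O[Si](C(C)C)(C(C)C)C(C)C | intermediate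
15 | (1S,2R)-1-(4-hydroxy-3,5-dimethoxyphenyl)-2-{4-[(E)-3-hydroxyprop-1-en-1-yl]-2,6-dimethoxyphenoxy}propane-1,3-diol | COc1cc([C@H](O)[C@@H](CO)Oc2c(OC)cc(/C=C/CO)cc2OC)cc(OC)c1O | target

**Step count**

Total steps: 9. Longest linear sequence: 9 steps (1 → 15); compounds 3, 9 and 12 are bought and enter directly.

**Steps most likely to fail**

1. Step 6. What may go wrong:
   - sluggish addition to the doubly ortho-oxygenated C4';
   - a base-induced 1,4 silyl shift from O9 to O8, after which the freed primary alkoxide is arylated instead;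
   - fluoride-induced loss of the aryl silyl ether;
   - hydride transfer from the alkoxide to the aldehyde (Meerwein–Ponndorf–Verley type).

   Fallback, setting out from 8 and returning at 11: the ether is made at C8 with inversion under neutral conditions instead of at C4'. Oxidation of 8 with Dess–Martin periodinane (NaHCO3, CH2Cl2) should give (S)-1-{3,5-dimethoxy-4-[(triisopropylsilyl)oxy]phenyl}-3-[(triisopropylsilyl)oxy]-1-{[2-(trimethylsilyl)ethoxy]methoxy}propan-2-one F1. Reduction with LiBH(s-Bu)3 (THF, −78 °C) under Felkin–Anh control by the C7–O bond should give the threo alcohol (1S,2S)-1-{3,5-dimethoxy-4-[(triisopropylsilyl)oxy]phenyl}-3-[(triisopropylsilyl)oxy]-1-{[2-(trimethylsilyl)ethoxy]methoxy}propan-2-ol F2. A Mitsunobu reaction of F2 with commercial 4-hydroxy-3,5-dimethoxybenzaldehyde (PPh3, DIAD, toluene, 0 °C → rt) should invert C8 and give 11.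

2. Step 9. What may go wrong: incomplete cleavage of the hindered benzylic SEM ether, or, at the temperature it needs, epimerisation at C7 through reversible quinone methide formation from the ring A phenoxide. Fallback, setting out from 14 and returning at 15: the acetal is removed first by a Lewis acid while the phenol is still silylated. MgBr2·OEt2 in Et2O–MeNO2 at rt should give (1S,2R)-1-{3,5-dimethoxy-4-[(triisopropylsilyl)oxy]phenyl}-2-{4-[(E)-3-hydroxyprop-1-en-1-yl]-2,6-dimethoxyphenoxy}-3-[(triisopropylsilyl)oxy]propan-1-ol F3. Both silyl ethers of F3 are then cleaved with Bu4NF buffered with AcOH (THF, 0 °C → rt) to give 15.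

3. Step 2. What may go wrong: poor facial selectivity, because α-chelated addition competes with the Felkin–Anh pathway and raises the share of the syn epimer. Fallback, setting out from 5 as obtained together with its C7 epimer and returning at 5: the mixture is oxidised with Dess–Martin periodinane (NaHCO3, CH2Cl2) to the single ketone {3,5-dimethoxy-4-[(triisopropylsilyl)oxy]phenyl}[(4R)-2,2-dimethyl-1,3-dioxolan-4-yl]methanone F4. Chelation-controlled reduction with Zn(BH4)2 (Et2O, −30 °C), with zinc bridging the carbonyl oxygen and the dioxolane oxygen on C8 and hydride arriving from the face of the C8 hydrogen, should give the anti alcohol 5.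

**Further compounds**

F1 | step 6 | (S)-1-{3,5-dimethoxy-4-[(triisopropylsilyl)oxy]phenyl}-3-[(triisopropylsilyl)oxy]-1-{[2-(trimethylsilyl)ethoxy]methoxy}propan-2-one | COc1cc([C@H](OCOCC[Si](C)(C)C)C(=O)CO[Si](C(C)C)(C(C)C)C(C)C)cc(OC)c1O[Si](C(C)C)(C(C)C)C(C)C
F2 | step 6 | (1S,2S)-1-{3,5-dimethoxy-4-[(triisopropylsilyl)oxy]phenyl}-3-[(triisopropylsilyl)oxy]-1-{[2-(trimethylsilyl)ethoxy]methoxy}propan-2-ol | COc1cc([C@H](OCOCC[Si](C)(C)C)[C@H](CO[Si](C(C)C)(C(C)C)C(C)C)O)cc(OC)c1O[Si](C(C)C)(C(C)C)C(C)C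
F3 | step 9 | (1S,2R)-1-{3,5-dimethoxy-4-[(triisopropylsilyl)oxy]phenyl}-2-{4-[(E)-3-hydroxyprop-1-en-1-yl]-2,6-dimethoxyphenoxy}-3-[(triisopropylsilyl)oxy]propan-1-ol | COc1cc([C@H](O)[C@@H](CO[Si](C(C)C)(C(C)C)C(C)C)Oc2c(OC)cc(/C=C/CO)cc2OC)cc(OC)c1O[Si](C(C)C)(C(C)C)C(C)C
F4 | step 2 | {3,5-dimethoxy-4-[(triisopropylsilyl)oxy]phenyl}[(4R)-2,2-dimethyl-1,3-dioxolan-4-yl]methanone | COc1cc(C(=O)[C@H]2COC(C)(C)O2)cc(OC)c1O[Si](C(C)C)(C(C)C)C(C)C
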